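**Plan**

- Retrosynthetic cuts, in order: (a) the four silyl ethers; (b) the C2–C3 bond of ring C, which leads back to a diazomethyl ketone whose O1 carries ring B as a plain benzyl ether; (c) the diazo group, back to an acetyl group; (d) the C8–CH2 bond, to an aryl iodide and a chiral primary alkylzinc; (e) the O1–CH2 ether bond, to a phloroacetophenone phenol and a benzyl alcohol; (f) the side chain at its stereocentre, to prenyl bromide and a senecioyl imide.
- Forward order: rings A and B are bought (2,4,6-trihydroxyacetophenone, 4-hydroxy-2-methoxybenzaldehyde) and joined through O1 by Mitsunobu etherification; the side chain is attached at C8 by Negishi coupling; the acetyl group becomes the diazoketone; ring C is closed last, then all silyl groups are removed at once.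
- Enabling feature: C2–H of ring C is a benzylic ether C–H, alpha to O1 and borne by the electron-rich 2-methoxy-4-oxyphenyl ring B, and it lies 1,6 to C3. A carbene at C3 can therefore insert into it, closing ring C and creating C2 from a simple benzyl ether.
- Stereochemistry: the side-chain centre comes from the (S)-4-benzyloxazolidinone auxiliary in a deconjugative dienolate alkylation; C2 comes from the chiral dirhodium carboxylate, which selects one of the two diastereotopic benzylic hydrogens.
- Helpers: the diazo group, the transient trifluoroacetyl group and the silyl ethers (chosen because they carry no C–H alpha to oxygen near the carbene) are all gone by the end of step 15.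

Key step: step 14

Assumption: the sense of induction of Rh2(PTTL)4 at the prochiral benzylic CH2 cannot be assigned in advance for this substrate; the route is written with the catalyst enantiomer that favours the 2S epimer.

Abbreviations: TIPS = triisopropylsilyl; TES = triethylsilyl; Rh2(PTTL)4 = dirhodium tetrakis[N-phthaloyl-tert-leucinate]; SPhos = 2-dicyclohexylphosphino-2',6'-dimethoxybiphenyl.

**Route**

Step 1
Reactants: 1 (4S)-4-benzyl-1,3-oxazolidin-2-one; 2 3-methylbut-2-enoyl chloride
Product: 3 (4S)-4-benzyl-3-(3-methylbut-2-enoyl)-1,3-oxazolidin-2-one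
Conditions: n-BuLi, THF, −78 °C; then 2, −78 to 0 °C
Reagents that add atoms: none
Why: N-acylation of the lithiated oxazolidinone with an acid chloride is the standard entry to Evans imides and touches no stereocentre.

Step 2
Reactants: 3 (4S)-4-benzyl-3-(3-methylbut-2-enoyl)-1,3-oxazolidin-2-one; 4 1-bromo-3-methylbut-2-ene (prenyl bromide)
Product: 5 (4S)-4-benzyl-3-[(2S)-5-methyl-2-(prop-1-en-2-yl)hex-4-enoyl]-1,3-oxazolidin-2-one
Conditions: NaN(SiMe3)2, THF, −78 °C; then 4, −78 to −40 °C
Reagents that add atoms: none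
Why: Deconjugative Evans alkylation, in which gamma-deprotonation gives the chelated sodium (Z)-dienolate of 3 and alkylation at its alpha-carbon on the face opposite the benzyl group should set the (S) centre and create the isopropenyl group in the same event.

Step 3
Reactants: 5 (4S)-4-benzyl-3-[(2S)-5-methyl-2-(prop-1-en-2-yl)hex-4-enoyl]-1,3-oxazolidin-2-one
Product: 6 (4S)-4-benzyl-3-{(2S)-2-[(3,3-dimethyloxiran-2-yl)methyl]-3-methylbut-3-enoyl}-1,3-oxazolidin-2-one (both epimers at the oxirane CH)
Conditions: mCPBA (1.05 equiv), CH2Cl2, −10 to 0 °C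
Reagents that add atoms: 3-chloroperoxybenzoic acid (mCPBA), OOC(=O)c1cccc(Cl)c1
Why: Prilezhaev epoxidation should select the electron-rich trisubstituted alkene over the 1,1-disubstituted isopropenyl alkene, which is also deactivated by the neighbouring imide, and the new oxirane centre is erased in step 4.

Step 4
Reactants: 6 (4S)-4-benzyl-3-{(2S)-2-[(3,3-dimethyloxiran-2-yl)methyl]-3-methylbut-3-enoyl}-1,3-oxazolidin-2-one
Product: 7 (2S)-5-methyl-2-(prop-1-en-2-yl)hexane-1,5-diol
Conditions: LiAlH4, THF, 0 °C to rt; H2O/aq NaOH work-up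
Reagents that add atoms: none
Why: Hydride reduction cleaves the imide to the primary alcohol with release of the auxiliary and opens the trisubstituted epoxide at its less substituted carbon to the tertiary alcohol, and the stereocentre should survive because hydride addition is faster than enolisation.

Step 5
Reactants: 7 (2S)-5-methyl-2-(prop-1-en-2-yl)hexane-1,5-diol
Product: 8 (5S)-6-iodo-2-methyl-5-(prop-1-en-2-yl)hexan-2-ol
Conditions: I2, PPh3, imidazole, CH2Cl2, 0 °C
Reagents that add atoms: iodine, II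
Why: The Appel iodination should take only the primary alcohol, since the tertiary alcohol is too hindered to form or displace an oxyphosphonium ion at this temperature.

Step 6
Reactants: 8 (5S)-6-iodo-2-methyl-5-(prop-1-en-2-yl)hexan-2-ol
Product: 9 triethyl{[(5S)-6-iodo-2-methyl-5-(prop-1-en-2-yl)hexan-2-yl]oxy}silane
Conditions: TESOTf, 2,6-lutidine, CH2Cl2, −78 to 0 °C
Reagents that add atoms: triethylsilyl trifluoromethanesulfonate, CC[Si](CC)(CC)OS(=O)(=O)C(F)(F)F
Why: Silylation with the silyl triflate covers the hindered tertiary alcohol so that it can neither quench the organozinc reagent of step 12 nor undergo O–H insertion in step 14.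

Step 7
Reactants: 10 1-(2,4,6-trihydroxyphenyl)ethan-1-one
Product: 11 1-[2-hydroxy-4,6-bis(triisopropylsilyloxy)phenyl]ethan-1-one
Conditions: TIPSCl (2.1 equiv), imidazole, DMF, 0 °C to rt
Reagents that add atoms: chlorotriisopropylsilane (TIPSCl), CC(C)[Si](Cl)(C(C)C)C(C)C
Why: Silylation should take the para hydroxyl and one ortho hydroxyl and then stop, because the last ortho hydroxyl is hydrogen-bonded to the ketone and shielded.

Step 8
Reactants: 11 1-[2-hydroxy-4,6-bis(triisopropylsilyloxy)phenyl]ethan-1-one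
Product: 12 1-[2-hydroxy-3-iodo-4,6-bis(triisopropylsilyloxy)phenyl]ethan-1-one
Conditions: NIS, CH2Cl2/MeCN, 0 °C to rt
Reagents that add atoms: N-iodosuccinimide, O=C1CCC(=O)N1I
Why: Electrophilic aromatic iodination should occur at C3, ortho to the free hydroxyl, because the only other open position is buried between two bulky TIPS ethers.

Step 9
Reactants: 13 4-hydroxy-2-methoxybenzaldehyde
Product: 14 2-methoxy-4-(triisopropylsilyloxy)benzaldehyde
Conditions: TIPSCl, imidazole, DMF, rt
Reagents that add atoms: chlorotriisopropylsilane (TIPSCl), CC(C)[Si](Cl)(C(C)C)C(C)C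
Why: Silylation of the single phenol protects the future 4'-oxygen in a form that leaves with the other silyl groups in the last step.

Step 10
Reactants: 14 2-methoxy-4-(triisopropylsilyloxy)benzaldehyde
Product: 15 [2-methoxy-4-(triisopropylsilyloxy)phenyl]methanol
Conditions: NaBH4, THF/EtOH, 0 °C
Reagents that add atoms: none
Why: Borohydride reduction of the aldehyde gives the benzylic alcohol without touching the aryl silyl ether, and no stereocentre is formed.

Step 11
Reactants: 12 1-[2-hydroxy-3-iodo-4,6-bis(triisopropylsilyloxy)phenyl]ethan-1-one; 15 [2-methoxy-4-(triisopropylsilyloxy)phenyl]methanol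
Product: 16 1-[3-iodo-2-{[2-methoxy-4-(triisopropylsilyloxy)phenyl]methoxy}-4,6-bis(triisopropylsilyloxy)phenyl]ethan-1-one
Conditions: PPh3, DIAD, THF, 0 °C to rt
Reagents that add atoms: none
Why: The Mitsunobu etherification alkylates the acidic chelated phenol with the primary benzylic alcohol under neutral conditions that spare the aryl silyl ethers, placing ring B on O1 as the benzyl ether whose CH2 becomes C2.

Step 12
Reactants: 9 triethyl{[(5S)-6-iodo-2-methyl-5-(prop-1-en-2-yl)hexan-2-yl]oxy}silane; 16 1-[3-iodo-2-{[2-methoxy-4-(triisopropylsilyloxy)phenyl]methoxy}-4,6-bis(triisopropylsilyloxy)phenyl]ethan-1-one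
Product: 18 1-[2-{[2-methoxy-4-(triisopropylsilyloxy)phenyl]methoxy}-3-[(2R)-5-methyl-2-(prop-1-en-2-yl)-5-(triethylsilyloxy)hexyl]-4,6-bis(triisopropylsilyloxy)phenyl]ethan-1-one, via alkylzinc iodide 17 (not isolated)
Conditions: 9, Zn dust, LiCl, THF, 40 °C; then 16, Pd(OAc)2 (5 mol %), SPhos (10 mol %), THF, 40 °C
Reagents that add atoms: zinc, [Zn] (supplies the zinc atom of 17 only; none of it remains in 18)
Why: LiCl-promoted zinc insertion into the primary C–I bond followed by Negishi coupling with a bulky biarylphosphine ligand should join the chain to the doubly ortho-substituted aryl iodide in the presence of the ketone, and the stereocentre beta to zinc is not involved.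

Step 13
Reactants: 18 1-[2-{[2-methoxy-4-(triisopropylsilyloxy)phenyl]methoxy}-3-[(2R)-5-methyl-2-(prop-1-en-2-yl)-5-(triethylsilyloxy)hexyl]-4,6-bis(triisopropylsilyloxy)phenyl]ethan-1-one
Product: 20 2-diazo-1-[2-{[2-methoxy-4-(triisopropylsilyloxy)phenyl]methoxy}-3-[(2R)-5-methyl-2-(prop-1-en-2-yl)-5-(triethylsilyloxy)hexyl]-4,6-bis(triisopropylsilyloxy)phenyl]ethan-1-one, via trifluoroacetyl ketone 19 (not isolated)
Conditions: LiN(SiMe3)2, THF, −78 °C; CF3CO2CH2CF3; aq HCl work-up; then MsN3, Et3N, H2O (1 equiv), MeCN, rt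
Reagents that add atoms: 2,2,2-trifluoroethyl trifluoroacetate, O=C(OCC(F)(F)F)C(F)(F)F (supplies the trifluoroacetyl group of 19 only); methanesulfonyl azide, CS(=O)(=O)N=[N+]=[N-] (supplies the two diazo nitrogens of 20)
Why: In this detrifluoroacetylative diazo transfer the lithium enolate of the methyl ketone is trifluoroacetylated to activate the alpha-carbon, and Regitz-type transfer from the sulfonyl azide then installs the diazo group with loss of the trifluoroacetyl helper under conditions mild enough for the silyl ethers and the benzyl ether.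

Step 14
Reactants: 20 2-diazo-1-[2-{[2-methoxy-4-(triisopropylsilyloxy)phenyl]methoxy}-3-[(2R)-5-methyl-2-(prop-1-en-2-yl)-5-(triethylsilyloxy)hexyl]-4,6-bis(triisopropylsilyloxy)phenyl]ethan-1-one
Product: 22 (2S)-2-[2-methoxy-4-(triisopropylsilyloxy)phenyl]-8-[(2R)-5-methyl-2-(prop-1-en-2-yl)-5-(triethylsilyloxy)hexyl]-5,7-bis(triisopropylsilyloxy)-2,3-dihydro-4H-chromen-4-one, via rhodium carbene 21 (not isolated)
Conditions: Rh2(PTTL)4 (2 mol %, enantiomer giving the drawn C2 configuration), CH2Cl2, 0 °C, slow addition of 20 at high dilution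
Reagents that add atoms: none
Why: The divalent rhodium carboxylate dimer Rh2(PTTL)4 takes N2 out of the diazoketone to give the electrophilic rhodium carbene 21, whose carbene carbon (future C3) takes up the hydridic benzylic C–H of the O1–CH2–aryl ether in a concerted, asynchronous three-centre insertion that forms the C3–C2 bond and returns the catalyst. The closest known reaction type is the dirhodium-catalysed intramolecular C–H insertion of 2-alkoxyaryl alpha-diazoketones into the ether alpha-C–H to give chroman-4-ones, together with the benzylic ether insertions of aryl diazoacetates that give 2-aryl-2,3-dihydrobenzofurans. Ring C closes as a six-membered ring by 1,6-insertion through a chair-like array C3–C4–C4a–C8a–O1–C2 with the ring B aryl group pseudo-equatorial. The new stereocentre C2 is set by the chiral carboxylate pocket of the catalyst, which selects one of the two diastereotopic benzylic hydrogens; the side-chain centre is too remote to interfere, and a C2 epimer would be a diastereomer that chromatography can remove. The step needs chemoselectivity for this C–H bond over capture of the carbene by O1 (oxonium ylide, then 1,2-benzyl shift), over cyclopropanation of the isopropenyl group and over O–H or other C–H insertion. This should be secured by the double activation of C2–H (alpha to O1 and benzylic to the donor-substituted ring B), by silyl groups on O5, O7, O4' and the tertiary alcohol that offer no O–H and no C–H alpha to oxygen within reach, by the low basicity of the doubly flanked aryl ether O1, and by slow addition at high dilution, since the alkene cannot reach the carbene within the molecule.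

Step 15
Reactants: 22 (2S)-2-[2-methoxy-4-(triisopropylsilyloxy)phenyl]-8-[(2R)-5-methyl-2-(prop-1-en-2-yl)-5-(triethylsilyloxy)hexyl]-5,7-bis(triisopropylsilyloxy)-2,3-dihydro-4H-chromen-4-one
Product: 23 (2S)-5,7-dihydroxy-8-[(2R)-5-hydroxy-5-methyl-2-(prop-1-en-2-yl)hexyl]-2-(4-hydroxy-2-methoxyphenyl)-2,3-dihydro-4H-chromen-4-one
Conditions: Bu4NF, AcOH (1:1, excess), THF, 0 °C to rt
Reagents that add atoms: none
Why: Fluoride should cleave the three phenolic TIPS ethers and the tertiary TES ether in one operation, while the acetic acid buffer keeps the medium from opening the flavanone to its chalcone, so both stereocentres should be retained.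

**Compound list**

1 | (4S)-4-benzyl-1,3-oxazolidin-2-one | O=C1N[C@@H](Cc2ccccc2)CO1 | starting material
2 | 3-methylbut-2-enoyl chloride | CC(C)=CC(=O)Cl | starting material
3 | (4S)-4-benzyl-3-(3-methylbut-2-enoyl)-1,3-oxazolidin-2-one | CC(C)=CC(=O)N1[C@@H](Cc2ccccc2)COC1=O | intermediate
4 | 1-bromo-3-methylbut-2-ene | CC(C)=CCBr | starting material
5 | (4S)-4-benzyl-3-[(2S)-5-methyl-2-(prop-1-en-2-yl)hex-4-enoyl]-1,3-oxazolidin-2-one | C=C(C)[C@H](CC=C(C)C)C(=O)N1[C@@H](Cc2ccccc2)COC1=O | intermediate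
6 | (4S)-4-benzyl-3-{(2S)-2-[(3,3-dimethyloxiran-2-yl)methyl]-3-methylbut-3-enoyl}-1,3-oxazolidin-2-one, both epimers at the oxirane CH | C=C(C)[C@H](CC1OC1(C)C)C(=O)N2[C@@H](Cc3ccccc3)COC2=O | intermediate
7 | (2S)-5-methyl-2-(prop-1-en-2-yl)hexane-1,5-diol | C=C(C)[C@H](CCC(C)(C)O)CO | intermediate
8 | (5S)-6-iodo-2-methyl-5-(prop-1-en-2-yl)hexan-2-ol | C=C(C)[C@H](CCC(C)(C)O)CI | intermediate
9 | triethyl{[(5S)-6-iodo-2-methyl-5-(prop-1-en-2-yl)hexan-2-yl]oxy}silane | C=C(C)[C@H](CCC(C)(C)O[Si](CC)(CC)CC)CI | intermediate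
10 | 1-(2,4,6-trihydroxyphenyl)ethan-1-one | CC(=O)c1c(O)cc(O)cc1O | starting material
11 | 1-[2-hydroxy-4,6-bis(triisopropylsilyloxy)phenyl]ethan-1-one | CC(=O)c1c(O)cc(O[Si](C(C)C)(C(C)C)C(C)C)cc1O[Si](C(C)C)(C(C)C)C(C)C | intermediate
12 | 1-[2-hydroxy-3-iodo-4,6-bis(triisopropylsilyloxy)phenyl]ethan-1-one | CC(=O)c1c(O)c(I)c(O[Si](C(C)C)(C(C)C)C(C)C)cc1O[Si](C(C)C)(C(C)C)C(C)C | intermediate
13 | 4-hydroxy-2-methoxybenzaldehyde | COc1cc(O)ccc1C=O | starting material
14 | 2-methoxy-4-(triisopropylsilyloxy)benzaldehyde | COc1cc(O[Si](C(C)C)(C(C)C)C(C)C)ccc1C=O | intermediate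
15 | [2-methoxy-4-(triisopropylsilyloxy)phenyl]methanol | COc1cc(O[Si](C(C)C)(C(C)C)C(C)C)ccc1CO | intermediate
16 | 1-[3-iodo-2-{[2-methoxy-4-(triisopropylsilyloxy)phenyl]methoxy}-4,6-bis(triisopropylsilyloxy)phenyl]ethan-1-one | CC(=O)c1c(OCc2ccc(O[Si](C(C)C)(C(C)C)C(C)C)cc2OC)c(I)c(O[Si](C(C)C)(C(C)C)C(C)C)cc1O[Si](C(C)C)(C(C)C)C(C)C | intermediate
17 | [(2S)-5-methyl-2-(prop-1-en-2-yl)-5-(triethylsilyloxy)hexyl]zinc iodide | C=C(C)[C@H](CCC(C)(C)O[Si](CC)(CC)CC)C[Zn]I | intermediate
18 | 1-[2-{[2-methoxy-4-(triisopropylsilyloxy)phenyl]methoxy}-3-[(2R)-5-methyl-2-(prop-1-en-2-yl)-5-(triethylsilyloxy)hexyl]-4,6-bis(triisopropylsilyloxy)phenyl]ethan-1-one | C=C(C)[C@H](CCC(C)(C)O[Si](CC)(CC)CC)Cc1c(O[Si](C(C)C)(C(C)C)C(C)C)cc(O[Si](C(C)C)(C(C)C)C(C)C)c(C(C)=O)c1OCc1ccc(O[Si](C(C)C)(C(C)C)C(C)C)cc1OC | intermediate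
19 | 4,4,4-trifluoro-1-[2-{[2-methoxy-4-(triisopropylsilyloxy)phenyl]methoxy}-3-[(2R)-5-methyl-2-(prop-1-en-2-yl)-5-(triethylsilyloxy)hexyl]-4,6-bis(triisopropylsilyloxy)phenyl]butane-1,3-dione | C=C(C)[C@H](CCC(C)(C)O[Si](CC)(CC)CC)Cc1c(O[Si](C(C)C)(C(C)C)C(C)C)cc(O[Si](C(C)C)(C(C)C)C(C)C)c(C(=O)CC(=O)C(F)(F)F)c1OCc1ccc(O[Si](C(C)C)(C(C)C)C(C)C)cc1OC | intermediate
20 | 2-diazo-1-[2-{[2-methoxy-4-(triisopropylsilyloxy)phenyl]methoxy}-3-[(2R)-5-methyl-2-(prop-1-en-2-yl)-5-(triethylsilyloxy)hexyl]-4,6-bis(triisopropylsilyloxy)phenyl]ethan-1-one | C=C(C)[C@H](CCC(C)(C)O[Si](CC)(CC)CC)Cc1c(O[Si](C(C)C)(C(C)C)C(C)C)cc(O[Si](C(C)C)(C(C)C)C(C)C)c(C(=O)C=[N+]=[N-])c1OCc1ccc(O[Si](C(C)C)(C(C)C)C(C)C)cc1OC | intermediate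
21 | rhodium carbene formed from 20 and Rh2(PTTL)4 by loss of N2 (carbene carbon on one rhodium; drawn in ionic form with the second rhodium and the four N-phthaloyl-tert-leucinate ligands as separate ions; ligand configuration not encoded in the SMILES) | C=C(C)[C@H](CCC(C)(C)O[Si](CC)(CC)CC)Cc1c(O[Si](C(C)C)(C(C)C)C(C)C)cc(O[Si](C(C)C)(C(C)C)C(C)C)c(C(=O)C=[Rh+2])c1OCc1ccc(O[Si](C(C)C)(C(C)C)C(C)C)cc1OC.[Rh+2].CC(C)(C)C(N1C(=O)c2ccccc2C1=O)C(=O)[O-].CC(C)(C)C(N1C(=O)c2ccccc2C1=O)C(=O)[O-].CC(C)(C)C(N1C(=O)c2ccccc2C1=O)C(=O)[O-].CC(C)(C)C(N1C(=O)c2ccccc2C1=O)C(=O)[O-] | intermediate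
22 | (2S)-2-[2-methoxy-4-(triisopropylsilyloxy)phenyl]-8-[(2R)-5-methyl-2-(prop-1-en-2-yl)-5-(triethylsilyloxy)hexyl]-5,7-bis(triisopropylsilyloxy)-2,3-dihydro-4H-chromen-4-one | C=C(C)[C@H](CCC(C)(C)O[Si](CC)(CC)CC)Cc1c(O[Si](C(C)C)(C(C)C)C(C)C)cc(O[Si](C(C)C)(C(C)C)C(C)C)c2c1O[C@H](c1ccc(O[Si](C(C)C)(C(C)C)C(C)C)cc1OC)CC2=O | intermediate
23 | (2S)-5,7-dihydroxy-8-[(2R)-5-hydroxy-5-methyl-2-(prop-1-en-2-yl)hexyl]-2-(4-hydroxy-2-methoxyphenyl)-2,3-dihydro-4H-chromen-4-one | C=C(C)[C@H](CCC(C)(C)O)Cc1c(O)cc(O)c2c1O[C@H](c1ccc(O)cc1OC)CC2=O | target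

**Summary**

Total step count: 15. Longest linear sequence: 10 steps (steps 1 to 6, then 12 to 15).

Steps most likely to fail:

1. Step 14. The carbene may be captured by the ether oxygen O1 and the resulting ylide may undergo 1,2-benzyl migration; with so hydridic a C–H bond the insertion may also become stepwise and lose facial selectivity; intermolecular cyclopropanation may compete if the concentration is too high. Fallback, from 18 back to 22, closing ring C through O1–C2 instead: oxidative cleavage of the electron-rich benzyl ether of 18 with DDQ in CH2Cl2/pH 7 buffer should give the 2-hydroxyacetophenone F1 and return aldehyde 14. Amine-mediated Claisen–Schmidt condensation of F1 with 14 (pyrrolidine, EtOH, 50 °C) should give the 2'-hydroxychalcone F2, whose oxa-Michael closure under the same amine gives 22 together with its 2R epimer F3. Because the side-chain centre is fixed, 22 and F3 are diastereomers and should be separable by chromatography; F3 can be re-equilibrated through F2 with the amine and recycled.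

2. Step 12. Oxidative addition and transmetalation at the iodide flanked by two ortho oxygen substituents may be slow, leaving time for protodezincation or beta-hydride elimination of the alkylpalladium species; the zinc insertion itself may stall. Fallback, from 9 and 16 back to 18, through boron instead of zinc: iodine–lithium exchange on 9 (t-BuLi, Et2O, −78 °C) gives the alkyllithium F4, which is trapped with 9-methoxy-9-borabicyclo[3.3.1]nonane as the lithium alkyl(methoxy)borate F5. B-alkyl Suzuki–Miyaura coupling of F5 with 16 (PdCl2(dppf), K3PO4, DMF/H2O, rt) should then give 18.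

3. Step 11. The chelated, doubly flanked phenol may react sluggishly, and the electron-rich benzylic oxyphosphonium ion may ionise and alkylate the ring carbon instead of oxygen. Fallback, from 15 and 12 back to 16, by Williamson etherification: 15 is converted with MsCl and Et3N in CH2Cl2 at 0 °C into the benzylic chloride 1-(chloromethyl)-2-methoxy-4-(triisopropylsilyloxy)benzene F6, and 12 is O-alkylated with F6 (K2CO3, Bu4NI cat., dry acetone, 40 °C) to give 16.

**Further compounds**

F1 | step 14 | 1-[2-hydroxy-3-[(2R)-5-methyl-2-(prop-1-en-2-yl)-5-(triethylsilyloxy)hexyl]-4,6-bis(triisopropylsilyloxy)phenyl]ethan-1-one | C=C(C)[C@H](CCC(C)(C)O[Si](CC)(CC)CC)Cc1c(O[Si](C(C)C)(C(C)C)C(C)C)cc(O[Si](C(C)C)(C(C)C)C(C)C)c(C(C)=O)c1O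
F2 | step 14 | (2E)-1-[2-hydroxy-3-[(2R)-5-methyl-2-(prop-1-en-2-yl)-5-(triethylsilyloxy)hexyl]-4,6-bis(triisopropylsilyloxy)phenyl]-3-[2-methoxy-4-(triisopropylsilyloxy)phenyl]prop-2-en-1-one | C=C(C)[C@H](CCC(C)(C)O[Si](CC)(CC)CC)Cc1c(O[Si](C(C)C)(C(C)C)C(C)C)cc(O[Si](C(C)C)(C(C)C)C(C)C)c(C(=O)/C=C/c2ccc(O[Si](C(C)C)(C(C)C)C(C)C)cc2OC)c1O
F3 | step 14 | (2R)-2-[2-methoxy-4-(triisopropylsilyloxy)phenyl]-8-[(2R)-5-methyl-2-(prop-1-en-2-yl)-5-(triethylsilyloxy)hexyl]-5,7-bis(triisopropylsilyloxy)-2,3-dihydro-4H-chromen-4-one | C=C(C)[C@H](CCC(C)(C)O[Si](CC)(CC)CC)Cc1c(O[Si](C(C)C)(C(C)C)C(C)C)cc(O[Si](C(C)C)(C(C)C)C(C)C)c2c1O[C@@H](c1ccc(O[Si](C(C)C)(C(C)C)C(C)C)cc1OC)CC2=O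
F4 | step 12 | [(2S)-5-methyl-2-(prop-1-en-2-yl)-5-(triethylsilyloxy)hexyl]lithium | C=C(C)[C@H](CCC(C)(C)O[Si](CC)(CC)CC)C[Li]
F5 | step 12 | lithium 9-methoxy-9-[(2S)-5-methyl-2-(prop-1-en-2-yl)-5-(triethylsilyloxy)hexyl]-9-boranuidabicyclo[3.3.1]nonane | C=C(C)[C@H](CCC(C)(C)O[Si](CC)(CC)CC)C[B-]1(OC)C2CCCC1CCC2.[Li+]
F6 | step 11 | 1-(chloromethyl)-2-methoxy-4-(triisopropylsilyloxy)benzene | COc1cc(O[Si](C(C)C)(C(C)C)C(C)C)ccc1CCl
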